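**Retrosynthetic overview**
1. Target ⇒ global desilylation and 8-O-acylation of the bicyclic 8-hydroxy lactone with 2-(silyloxymethyl)acrylic acid.
2. Ten-membered carbocycle ⇒ ring-closing metathesis at C1=C10 of a methallyl/butenyl diene (this ring is formed last).
3. C8–C9 ⇒ reagent-controlled methallylboration of a C8 aldehyde (sets C8).
4. γ-Lactone ⇒ Evans syn-aldol of an N-succinyl oxazolidinone with an (E)-enal and lactonisation in the flask (key C6–C7 bond, sets C6 and C7, lactone ring formed first); C11 methyl by trans-alkylation.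
5. Enal ⇒ but-2-yne-1,4-diol by hydroalumination/iodination and Negishi coupling (fixes the C4=C5 geometry).

Assumption: the target is taken exactly as drawn, i.e. 6R,7R,8S,11S (germacrane numbering C1–C15, C12 = lactone carbonyl), trans-fused lactone, both ring alkenes cis within the ring. Abbreviations: TBDPS = tert-butyldiphenylsilyl, TBS = tert-butyldimethylsilyl, Ipc = isopinocampheyl.

**Step 1**
Reactants: 1 but-2-yne-1,4-diol
Product: 2 4-(TBDPS-oxy)but-2-yn-1-ol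
Conditions: 1 (3 equiv), TBDPSCl (1 equiv), imidazole, DMF, 0 → 23 °C
Reagents that add atoms: tert-butyl(chloro)diphenylsilane, CC(C)(C)[Si](Cl)(c1ccccc1)c1ccccc1
Why: Silyl ether formation on one hydroxyl; the excess of cheap, water-soluble diol makes the monosilylation statistical in favour of 2.

**Step 2**
Reactants: 2 4-(TBDPS-oxy)but-2-yn-1-ol
Product: 4 (2Z)-4-(TBDPS-oxy)-3-iodobut-2-en-1-ol, via cyclic vinylalanate 3 (not isolated)
Conditions: NaAlH2(OCH2CH2OCH3)2 (Red-Al, 1.6 equiv), THF, 0 °C; then I2, THF, −78 → 0 °C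
Reagents that add atoms: iodine, II
Why: Hydroxyl-directed trans-hydroalumination puts aluminium on C3 in a five-membered alanate, and iodinolysis with retention gives the Z-iodide that fixes the later C4=C5 geometry; low temperature prevents β-elimination to the allene.

**Step 3**
Reactants: 4 (2Z)-4-(TBDPS-oxy)-3-iodobut-2-en-1-ol
Product: 5 (2E)-3-(TBDPS-oxymethyl)hepta-2,6-dien-1-ol
Conditions: CH2=CHCH2CH2ZnBr (2.5 equiv), Pd(dppf)Cl2 (5 mol %), THF, 23 → 50 °C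
Reagents that add atoms: but-3-enylzinc bromide, C=CCC[Zn]Br
Why: Negishi sp2–sp3 coupling proceeds with retention of alkene geometry, so the butenyl chain (C3–C1) ends up cis to the carbinol carbon (C6); dppf suppresses β-hydride elimination.

**Step 4**
Reactants: 5 (2E)-3-(TBDPS-oxymethyl)hepta-2,6-dien-1-ol
Product: 6 (2E)-3-(TBDPS-oxymethyl)hepta-2,6-dienal
Conditions: Dess–Martin periodinane, NaHCO3, CH2Cl2, 0 → 23 °C
Reagents that add atoms: none
Why: Buffered Dess–Martin oxidation of the allylic alcohol gives the enal without E/Z isomerisation.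

**Step 5**
Reactants: 7 (4S)-4-benzyl-1,3-oxazolidin-2-one; 8 methyl 4-chloro-4-oxobutanoate
Product: 9 methyl 4-[(4S)-4-benzyl-2-oxo-1,3-oxazolidin-3-yl]-4-oxobutanoate
Conditions: Et3N, DMAP (10 mol %), CH2Cl2, 0 → 23 °C
Reagents that add atoms: none
Why: DMAP-catalysed N-acylation of the Evans auxiliary by the acid chloride.

**Step 6**
Reactants: 9 methyl 4-[(4S)-4-benzyl-2-oxo-1,3-oxazolidin-3-yl]-4-oxobutanoate; 6 (2E)-3-(TBDPS-oxymethyl)hepta-2,6-dienal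
Product: 12 (4S)-4-benzyl-3-{[(2R,3S)-2-[(1E)-2-(TBDPS-oxymethyl)hexa-1,5-dien-1-yl]-5-oxooxolan-3-yl]carbonyl}-1,3-oxazolidin-2-one, via boron enolate 10 (not isolated), via boron aldolate 11 (not isolated)
Conditions: n-Bu2BOTf, i-Pr2NEt, CH2Cl2, 0 °C; then 6, −78 → 23 °C; then pH 7 buffer, MeOH, 30% H2O2, 0 °C
Reagents that add atoms: none
Why: Evans syn-aldol reaction: the Z-boron enolate reacts through a Zimmerman–Traxler chair with auxiliary-controlled facial selectivity to set C6 and C7 (the fragment-joining C6–C7 bond), and the aldolate oxygen closes onto the methyl ester to give the trans-4,5-disubstituted γ-lactone.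

**Step 7**
Reactants: 12 (4S)-4-benzyl-3-{[(2R,3S)-2-[(1E)-2-(TBDPS-oxymethyl)hexa-1,5-dien-1-yl]-5-oxooxolan-3-yl]carbonyl}-1,3-oxazolidin-2-one
Product: 14 (2R,3S)-2-[(1E)-2-(TBDPS-oxymethyl)hexa-1,5-dien-1-yl]-5-oxooxolane-3-carboxylic acid, via lithium percarboxylate 13 (not isolated)
Conditions: LiOH, 30% H2O2, THF/H2O (3:1), 0 °C; then aq. Na2SO3; then 1 M HCl to pH 3
Reagents that add atoms: hydrogen peroxide (acting as lithium hydroperoxide), OO
Why: Hydroperoxide attacks the exocyclic imide carbonyl selectively (Evans auxiliary cleavage), leaving the lactone and the C7 stereocentre intact.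

**Step 8**
Reactants: 14 (2R,3S)-2-[(1E)-2-(TBDPS-oxymethyl)hexa-1,5-dien-1-yl]-5-oxooxolane-3-carboxylic acid
Product: 16 (2R,3S,4S)-2-[(1E)-2-(TBDPS-oxymethyl)hexa-1,5-dien-1-yl]-4-methyl-5-oxooxolane-3-carboxylic acid, via disodium enolate carboxylate 15 (not isolated)
Conditions: NaN(SiMe3)2 (2.2 equiv), THF, −78 °C; then MeI, −78 → −40 °C; then 1 M HCl
Reagents that add atoms: iodomethane, CI
Why: Enolate alkylation of the lactone dianion occurs anti to the adjacent C7 carboxylate, giving the all-trans lactone with the 11S methyl group.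

**Step 9**
Reactants: 16 (2R,3S,4S)-2-[(1E)-2-(TBDPS-oxymethyl)hexa-1,5-dien-1-yl]-4-methyl-5-oxooxolane-3-carboxylic acid
Product: 18 (3S,4R,5R)-5-[(1E)-2-(TBDPS-oxymethyl)hexa-1,5-dien-1-yl]-4-(hydroxymethyl)-3-methyloxolan-2-one, via isobutyl carbonic anhydride 17 (not isolated)
Conditions: i-BuOCOCl, N-methylmorpholine, THF, −15 °C; then NaBH4, H2O, −15 → 0 °C, 15 min; cold aq. NH4Cl
Reagents that add atoms: none
Why: Mixed-anhydride activation lets NaBH4 reduce the acid in the presence of the lactone and alkenes; the short, cold, quickly neutralised reduction avoids migration of the lactone to the new hydroxyl.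

**Step 10**
Reactants: 18 (3S,4R,5R)-5-[(1E)-2-(TBDPS-oxymethyl)hexa-1,5-dien-1-yl]-4-(hydroxymethyl)-3-methyloxolan-2-one
Product: 19 (2R,3S,4S)-2-[(1E)-2-(TBDPS-oxymethyl)hexa-1,5-dien-1-yl]-4-methyl-5-oxooxolane-3-carbaldehyde
Conditions: Dess–Martin periodinane, NaHCO3, CH2Cl2, 0 → 23 °C; used at once
Reagents that add atoms: none
Why: Neutral Dess–Martin oxidation gives the β-acyloxy aldehyde without base, so neither β-elimination nor C7 epimerisation is triggered.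

**Step 11**
Reactants: 19 (2R,3S,4S)-2-[(1E)-2-(TBDPS-oxymethyl)hexa-1,5-dien-1-yl]-4-methyl-5-oxooxolane-3-carbaldehyde
Product: 21 (3S,4R,5R)-5-[(1E)-2-(TBDPS-oxymethyl)hexa-1,5-dien-1-yl]-4-[(1S)-1-hydroxy-3-methylbut-3-en-1-yl]-3-methyloxolan-2-one, via diisopinocampheylborinate 20 (not isolated)
Conditions: (−)-Ipc2BOMe, CH2=C(CH3)CH2MgCl, Et2O, 0 → 23 °C; then 19, −78 °C; then pH 7 buffer, MeOH, 30% H2O2, 0 → 23 °C
Reagents that add atoms: 2-methylallylmagnesium chloride, CC(=C)C[Mg]Cl, delivered as (−)-B-(2-methylallyl)diisopinocampheylborane, CC(=C)CB([C@@H]1C[C@@H]2C[C@@H](C2(C)C)[C@H]1C)[C@@H]1C[C@@H]2C[C@@H](C2(C)C)[C@H]1C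
Why: Brown asymmetric methallylboration through a chair transition state gives reagent-controlled addition to one aldehyde face and sets C8 as S (the borane from (+)-α-pinene; its enantiomer would give 8R); the buffered, base-free work-up keeps the new γ-hydroxyl from attacking the lactone.

**Step 12**
Reactants: 21 (3S,4R,5R)-5-[(1E)-2-(TBDPS-oxymethyl)hexa-1,5-dien-1-yl]-4-[(1S)-1-hydroxy-3-methylbut-3-en-1-yl]-3-methyloxolan-2-one
Product: 22 (3S,3aR,4S,6Z,10E,11aR)-10-(TBDPS-oxymethyl)-4-hydroxy-3,6-dimethyl-3a,4,5,8,9,11a-hexahydrocyclodeca[b]furan-2(3H)-one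
Conditions: second-generation Hoveyda–Grubbs catalyst [RuCl2(H2IMes)(=CH-C6H4-2-O-i-Pr)] (15 mol %, in portions), 1,4-benzoquinone (30 mol %), toluene (1 mM), 90 °C
Reagents that add atoms: none
Why: Ring-closing metathesis between the terminal vinyl and the methallyl group, driven by loss of ethene; a ten-membered ring accommodates the new trisubstituted alkene as the ring-cis (6Z) isomer, and the hindered, doubly allylically oxygenated C4=C5 alkene stays out of the reaction.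

**Step 13**
Reactants: 23 ethyl 2-(hydroxymethyl)prop-2-enoate
Product: 24 ethyl 2-(TBS-oxymethyl)prop-2-enoate
Conditions: TBSCl, imidazole, CH2Cl2, 0 → 23 °C
Reagents that add atoms: tert-butyl(chloro)dimethylsilane, CC(C)(C)[Si](C)(C)Cl
Why: Standard silyl ether protection of the primary allylic hydroxyl.

**Step 14**
Reactants: 24 ethyl 2-(TBS-oxymethyl)prop-2-enoate
Product: 25 2-(TBS-oxymethyl)prop-2-enoic acid
Conditions: LiOH, THF/H2O (3:1), 0 → 23 °C; then 1 M HCl to pH 3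
Reagents that add atoms: lithium hydroxide, [Li+].[OH-]
Why: Saponification of the ethyl ester; the α-substituent slows conjugate addition and the TBS ether survives brief mild acidification.

**Step 15**
Reactants: 22 (3S,3aR,4S,6Z,10E,11aR)-10-(TBDPS-oxymethyl)-4-hydroxy-3,6-dimethyl-3a,4,5,8,9,11a-hexahydrocyclodeca[b]furan-2(3H)-one; 25 2-(TBS-oxymethyl)prop-2-enoic acid
Product: 26 (3S,3aR,4S,6Z,10E,11aR)-10-(TBDPS-oxymethyl)-3,6-dimethyl-2-oxo-2,3,3a,4,5,8,9,11a-octahydrocyclodeca[b]furan-4-yl 2-(TBS-oxymethyl)prop-2-enoate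
Conditions: DCC, DMAP (0.3 equiv), CH2Cl2, 0 → 23 °C
Reagents that add atoms: none
Why: Steglich esterification acylates the 8-hydroxyl with retention at C8 under conditions that do not open or migrate the lactone.

**Step 16**
Reactants: 26 (3S,3aR,4S,6Z,10E,11aR)-10-(TBDPS-oxymethyl)-3,6-dimethyl-2-oxo-2,3,3a,4,5,8,9,11a-octahydrocyclodeca[b]furan-4-yl 2-(TBS-oxymethyl)prop-2-enoate
Product: 27 (3S,3aR,4S,6Z,10E,11aR)-10-(hydroxymethyl)-3,6-dimethyl-2-oxo-2,3,3a,4,5,8,9,11a-octahydrocyclodeca[b]furan-4-yl 2-(hydroxymethyl)prop-2-enoate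
Conditions: HF·pyridine, pyridine, THF, 0 → 23 °C
Reagents that add atoms: none
Why: Fluoride-driven cleavage of both silyl ethers (strong Si–F bond) under buffered, non-basic conditions that spare the acrylate ester and the lactone.

**Compound list**
1 | but-2-yne-1,4-diol | OCC#CCO | starting material
2 | 4-[(tert-butyldiphenylsilyl)oxy]but-2-yn-1-ol | OCC#CCO[Si](c1ccccc1)(c1ccccc1)C(C)(C)C | intermediate
3 | sodium 3-{[(tert-butyldiphenylsilyl)oxy]methyl}-2,2-bis(2-methoxyethoxy)-2,5-dihydro-1,2-oxaaluminol-2-uide (cyclic vinylalanate) | [Na+].COCCO[Al-]1(OCCOC)OCC=C1CO[Si](c1ccccc1)(c1ccccc1)C(C)(C)C | intermediate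
4 | (2Z)-4-[(tert-butyldiphenylsilyl)oxy]-3-iodobut-2-en-1-ol | OC/C=C(\I)CO[Si](c1ccccc1)(c1ccccc1)C(C)(C)C | intermediate
5 | (2E)-3-{[(tert-butyldiphenylsilyl)oxy]methyl}hepta-2,6-dien-1-ol | OC/C=C(\CCC=C)CO[Si](c1ccccc1)(c1ccccc1)C(C)(C)C | intermediate
6 | (2E)-3-{[(tert-butyldiphenylsilyl)oxy]methyl}hepta-2,6-dienal | O=C/C=C(\CCC=C)CO[Si](c1ccccc1)(c1ccccc1)C(C)(C)C | intermediate
7 | (4S)-4-benzyl-1,3-oxazolidin-2-one | O=C1N[C@@H](Cc2ccccc2)CO1 | starting material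
8 | methyl 4-chloro-4-oxobutanoate | COC(=O)CCC(Cl)=O | starting material
9 | methyl 4-[(4S)-4-benzyl-2-oxo-1,3-oxazolidin-3-yl]-4-oxobutanoate | O=C1OC[C@H](Cc2ccccc2)N1C(=O)CCC(=O)OC | intermediate
10 | (Z)-dibutylboron enolate of 9 | CCCCB(CCCC)O/C(=C\CC(=O)OC)N1C(=O)OC[C@@H]1Cc1ccccc1 | intermediate
11 | methyl (3S,4R,5E)-3-{[(4S)-4-benzyl-2-oxo-1,3-oxazolidin-3-yl]carbonyl}-6-{[(tert-butyldiphenylsilyl)oxy]methyl}-4-[(dibutylboranyl)oxy]deca-5,9-dienoate (boron aldolate) | O=C1OC[C@H](Cc2ccccc2)N1C(=O)[C@@H](CC(=O)OC)[C@H](OB(CCCC)CCCC)/C=C(\CCC=C)CO[Si](c1ccccc1)(c1ccccc1)C(C)(C)C | intermediate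
12 | (4S)-4-benzyl-3-{[(2R,3S)-2-[(1E)-2-{[(tert-butyldiphenylsilyl)oxy]methyl}hexa-1,5-dien-1-yl]-5-oxooxolan-3-yl]carbonyl}-1,3-oxazolidin-2-one | O=C1OC[C@H](Cc2ccccc2)N1C(=O)[C@H]1CC(=O)O[C@@H]1/C=C(\CCC=C)CO[Si](c1ccccc1)(c1ccccc1)C(C)(C)C | intermediate
13 | lithium (2R,3S)-2-[(1E)-2-{[(tert-butyldiphenylsilyl)oxy]methyl}hexa-1,5-dien-1-yl]-5-oxooxolane-3-carboperoxoate | [Li+].[O-]OC(=O)[C@H]1CC(=O)O[C@@H]1/C=C(\CCC=C)CO[Si](c1ccccc1)(c1ccccc1)C(C)(C)C | intermediate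
14 | (2R,3S)-2-[(1E)-2-{[(tert-butyldiphenylsilyl)oxy]methyl}hexa-1,5-dien-1-yl]-5-oxooxolane-3-carboxylic acid | OC(=O)[C@H]1CC(=O)O[C@@H]1/C=C(\CCC=C)CO[Si](c1ccccc1)(c1ccccc1)C(C)(C)C | intermediate
15 | disodium salt of 14 deprotonated at the carboxyl group and at the lactone α-carbon (enolate carboxylate) | [Na+].[Na+].[O-]C(=O)[C@H]1C=C([O-])O[C@@H]1/C=C(\CCC=C)CO[Si](c1ccccc1)(c1ccccc1)C(C)(C)C | intermediate
16 | (2R,3S,4S)-2-[(1E)-2-{[(tert-butyldiphenylsilyl)oxy]methyl}hexa-1,5-dien-1-yl]-4-methyl-5-oxooxolane-3-carboxylic acid | OC(=O)[C@H]1[C@H](C)C(=O)O[C@@H]1/C=C(\CCC=C)CO[Si](c1ccccc1)(c1ccccc1)C(C)(C)C | intermediate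
17 | mixed anhydride of 16 with isobutyl hydrogen carbonate | CC(C)COC(=O)OC(=O)[C@H]1[C@H](C)C(=O)O[C@@H]1/C=C(\CCC=C)CO[Si](c1ccccc1)(c1ccccc1)C(C)(C)C | intermediate
18 | (3S,4R,5R)-5-[(1E)-2-{[(tert-butyldiphenylsilyl)oxy]methyl}hexa-1,5-dien-1-yl]-4-(hydroxymethyl)-3-methyloxolan-2-one | OC[C@H]1[C@H](C)C(=O)O[C@@H]1/C=C(\CCC=C)CO[Si](c1ccccc1)(c1ccccc1)C(C)(C)C | intermediate
19 | (2R,3S,4S)-2-[(1E)-2-{[(tert-butyldiphenylsilyl)oxy]methyl}hexa-1,5-dien-1-yl]-4-methyl-5-oxooxolane-3-carbaldehyde | O=C[C@H]1[C@H](C)C(=O)O[C@@H]1/C=C(\CCC=C)CO[Si](c1ccccc1)(c1ccccc1)C(C)(C)C | intermediate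
20 | O-diisopinocampheylboranyl derivative (borinate) of 21 | CC(=C)C[C@H](OB([C@@H]3C[C@@H]4C[C@@H](C4(C)C)[C@H]3C)[C@@H]5C[C@@H]6C[C@@H](C6(C)C)[C@H]5C)[C@H]1[C@H](C)C(=O)O[C@@H]1/C=C(\CCC=C)CO[Si](c1ccccc1)(c1ccccc1)C(C)(C)C | intermediate
21 | (3S,4R,5R)-5-[(1E)-2-{[(tert-butyldiphenylsilyl)oxy]methyl}hexa-1,5-dien-1-yl]-4-[(1S)-1-hydroxy-3-methylbut-3-en-1-yl]-3-methyloxolan-2-one | CC(=C)C[C@H](O)[C@H]1[C@H](C)C(=O)O[C@@H]1/C=C(\CCC=C)CO[Si](c1ccccc1)(c1ccccc1)C(C)(C)C | intermediate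
22 | (3S,3aR,4S,6Z,10E,11aR)-10-{[(tert-butyldiphenylsilyl)oxy]methyl}-4-hydroxy-3,6-dimethyl-3a,4,5,8,9,11a-hexahydrocyclodeca[b]furan-2(3H)-one | O[C@H]1C/C(C)=C\CC/C(CO[Si](c3ccccc3)(c3ccccc3)C(C)(C)C)=C\[C@H]2OC(=O)[C@@H](C)[C@H]12 | intermediate
23 | ethyl 2-(hydroxymethyl)prop-2-enoate | C=C(CO)C(=O)OCC | starting material
24 | ethyl 2-{[(tert-butyldimethylsilyl)oxy]methyl}prop-2-enoate | C=C(CO[Si](C)(C)C(C)(C)C)C(=O)OCC | intermediate
25 | 2-{[(tert-butyldimethylsilyl)oxy]methyl}prop-2-enoic acid | C=C(CO[Si](C)(C)C(C)(C)C)C(=O)O | intermediate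
26 | (3S,3aR,4S,6Z,10E,11aR)-10-{[(tert-butyldiphenylsilyl)oxy]methyl}-3,6-dimethyl-2-oxo-2,3,3a,4,5,8,9,11a-octahydrocyclodeca[b]furan-4-yl 2-{[(tert-butyldimethylsilyl)oxy]methyl}prop-2-enoate | C=C(CO[Si](C)(C)C(C)(C)C)C(=O)O[C@H]1C/C(C)=C\CC/C(CO[Si](c3ccccc3)(c3ccccc3)C(C)(C)C)=C\[C@H]2OC(=O)[C@@H](C)[C@H]12 | intermediate
27 | (3S,3aR,4S,6Z,10E,11aR)-10-(hydroxymethyl)-3,6-dimethyl-2-oxo-2,3,3a,4,5,8,9,11a-octahydrocyclodeca[b]furan-4-yl 2-(hydroxymethyl)prop-2-enoate | C=C(CO)C(=O)O[C@H]1C/C(C)=C\CC/C(CO)=C\[C@H]2OC(=O)[C@@H](C)[C@H]12 | target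

**Step count and risks**
Total: 16 steps. Longest linear sequence: 13 steps (1–4, 6–12, 15, 16); step 5 and steps 13–14 are side branches.

Most likely to fail, step 12 (ring-closing metathesis to a ten-membered ring with a trisubstituted alkene; oligomers or diversion through the C4=C5 alkene are possible). Fallback: close the ring by a Nozaki–Hiyama–Kishi reaction and place the alkene afterwards; it sets out from aldehyde 19 and returns at ester 26. Asymmetric 2-bromoallylation of 19 (Corey's chiral 1,2-diphenylethylenediamine bis(p-toluenesulfonamide) bromoborane with tributyl(2-bromoallyl)stannane, CH2Cl2, −78 °C, controller enantiomer chosen for 8S) gives the (8S)-2-bromoallyl carbinol F1. Esterification with acid 25 (DCC, DMAP) gives the acyclic 8-O-acyl ester F2. The terminal vinyl group, the only unhindered electron-rich alkene left, is dihydroxylated (OsO4 cat., N-methylmorpholine N-oxide) to the 1,2-diol F3 and cleaved with NaIO4 to the C1 aldehyde F4. CrCl2 with catalytic NiCl2 in DMSO at high dilution joins C1 to C10 and gives the ten-membered allylic alcohol F5, which carries an exocyclic methylene on C10 (either C1 epimer serves). Myers reductive 1,3-transposition (2-nitrobenzenesulfonylhydrazine, PPh3, diethyl azodicarboxylate, THF, −30 → 23 °C) passes through the Mitsunobu adduct N-sulfonylhydrazine F6 and the allylic diazene F7. The diazene loses N2 in a retro-ene step that moves the double bond to C1=C10 and turns the methylene into the C14 methyl; ring strain and allylic strain both favour C2 cis to C9, which is the ring-cis alkene of 26.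

Second, step 11 (the β-acyloxy aldehyde 19 can eliminate or epimerise, and the allylboration must override the substrate bias). Fallback: make C8–C9 at the ketone level and set C8 by reduction, bypassing steps 9–11; it sets out from acid 16 and returns at alcohol 21. Oxalyl chloride with catalytic DMF in CH2Cl2 at 0 °C gives the acid chloride F8. Palladium-catalysed acylation of tributyl(2-methylallyl)stannane (Pd(PPh3)4 cat., THF, 50 °C) gives the β,γ-unsaturated ketone F9. Reduction with (R)-2-methyl-CBS-oxazaborolidine and catecholborane in toluene at −78 °C (branched ring carbon as the large group) delivers the 8S alcohol 21.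

Third, step 15 (acylation of the hindered 8-hydroxyl with an α-substituted acrylic acid on the most precious material). Fallback: build the side chain on the substrate; it sets out from alcohol 22 and returns at target 27. Acryloyl chloride and Et3N in CH2Cl2 at −20 °C give the 8-O-acrylate F10. A Baylis–Hillman reaction with aqueous formaldehyde (DABCO, dioxane/H2O, 23 °C) gives the 2-(hydroxymethyl)acrylate F11, still silylated at C15. HF·pyridine then removes the TBDPS group to give 27.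

**Further compounds**
F1 | step 12 | (3S,4R,5R)-4-[(1S)-3-bromo-1-hydroxybut-3-en-1-yl]-5-[(1E)-2-{[(tert-butyldiphenylsilyl)oxy]methyl}hexa-1,5-dien-1-yl]-3-methyloxolan-2-one | C=C(Br)C[C@H](O)[C@H]1[C@H](C)C(=O)O[C@@H]1/C=C(\CCC=C)CO[Si](c1ccccc1)(c1ccccc1)C(C)(C)C
F2 | step 12 | (1S)-3-bromo-1-[(2R,3R,4S)-2-[(1E)-2-{[(tert-butyldiphenylsilyl)oxy]methyl}hexa-1,5-dien-1-yl]-4-methyl-5-oxooxolan-3-yl]but-3-en-1-yl 2-{[(tert-butyldimethylsilyl)oxy]methyl}prop-2-enoate | C=C(CO[Si](C)(C)C(C)(C)C)C(=O)O[C@@H](CC(Br)=C)[C@H]1[C@H](C)C(=O)O[C@@H]1/C=C(\CCC=C)CO[Si](c1ccccc1)(c1ccccc1)C(C)(C)C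
F3 | step 12 | 5,6-dihydroxyhex-1-enyl analogue of F2 (terminal vinyl converted to the 1,2-diol, diol carbon as a mixture) | C=C(CO[Si](C)(C)C(C)(C)C)C(=O)O[C@@H](CC(Br)=C)[C@H]1[C@H](C)C(=O)O[C@@H]1/C=C(\CCC(O)CO)CO[Si](c1ccccc1)(c1ccccc1)C(C)(C)C
F4 | step 12 | 5-oxopent-1-enyl analogue of F2 (C1 aldehyde) | C=C(CO[Si](C)(C)C(C)(C)C)C(=O)O[C@@H](CC(Br)=C)[C@H]1[C@H](C)C(=O)O[C@@H]1/C=C(\CCC=O)CO[Si](c1ccccc1)(c1ccccc1)C(C)(C)C
F5 | step 12 | (3S,3aR,4S,10E,11aR)-10-{[(tert-butyldiphenylsilyl)oxy]methyl}-7-hydroxy-3-methyl-6-methylidene-2-oxodecahydrocyclodeca[b]furan-4-yl-type allylic alcohol (9,10-alkene retained; C7 epimers) esterified with 25 | C=C(CO[Si](C)(C)C(C)(C)C)C(=O)O[C@H]1CC(=C)C(O)CC/C(CO[Si](c3ccccc3)(c3ccccc3)C(C)(C)C)=C\[C@H]2OC(=O)[C@@H](C)[C@H]12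
F6 | step 12 | N-alkyl-N-(2-nitrobenzenesulfonyl)hydrazine formed from F5 at C7 (cyclodeca[b]furan numbering) | C=C(CO[Si](C)(C)C(C)(C)C)C(=O)O[C@H]1CC(=C)C(N(N)S(=O)(=O)c4ccccc4[N+](=O)[O-])CC/C(CO[Si](c3ccccc3)(c3ccccc3)C(C)(C)C)=C\[C@H]2OC(=O)[C@@H](C)[C@H]12
F7 | step 12 | allylic monoalkyl diazene derived from F6 | C=C(CO[Si](C)(C)C(C)(C)C)C(=O)O[C@H]1CC(=C)C(N=N)CC/C(CO[Si](c3ccccc3)(c3ccccc3)C(C)(C)C)=C\[C@H]2OC(=O)[C@@H](C)[C@H]12
F8 | step 11 | (2R,3S,4S)-2-[(1E)-2-{[(tert-butyldiphenylsilyl)oxy]methyl}hexa-1,5-dien-1-yl]-4-methyl-5-oxooxolane-3-carbonyl chloride | ClC(=O)[C@H]1[C@H](C)C(=O)O[C@@H]1/C=C(\CCC=C)CO[Si](c1ccccc1)(c1ccccc1)C(C)(C)C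
F9 | step 11 | (3S,4S,5R)-5-[(1E)-2-{[(tert-butyldiphenylsilyl)oxy]methyl}hexa-1,5-dien-1-yl]-3-methyl-4-(3-methylbut-3-enoyl)oxolan-2-one | CC(=C)CC(=O)[C@H]1[C@H](C)C(=O)O[C@@H]1/C=C(\CCC=C)CO[Si](c1ccccc1)(c1ccccc1)C(C)(C)C
F10 | step 15 | (3S,3aR,4S,6Z,10E,11aR)-10-{[(tert-butyldiphenylsilyl)oxy]methyl}-3,6-dimethyl-2-oxo-2,3,3a,4,5,8,9,11a-octahydrocyclodeca[b]furan-4-yl prop-2-enoate | C=CC(=O)O[C@H]1C/C(C)=C\CC/C(CO[Si](c3ccccc3)(c3ccccc3)C(C)(C)C)=C\[C@H]2OC(=O)[C@@H](C)[C@H]12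
F11 | step 15 | (3S,3aR,4S,6Z,10E,11aR)-10-{[(tert-butyldiphenylsilyl)oxy]methyl}-3,6-dimethyl-2-oxo-2,3,3a,4,5,8,9,11a-octahydrocyclodeca[b]furan-4-yl 2-(hydroxymethyl)prop-2-enoate | C=C(CO)C(=O)O[C@H]1C/C(C)=C\CC/C(CO[Si](c3ccccc3)(c3ccccc3)C(C)(C)C)=C\[C@H]2OC(=O)[C@@H](C)[C@H]12
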